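**Assumption:** positions are given in germacrane numbering (ring C1–C10; C1=C10 alkene carrying C14; C4–C5 epoxide carrying C15; C7 carrying C11(=C13)–C12; C9 carrying the angelate), and the target is read as 4S,5R,7S,9S with a (2R,3S)-3-hydroxy-2-methylbutanoate.

## Retrosynthetic overview

1. The oxirane is made last, by hydroxyl-directed asymmetric epoxidation of the C15 allylic alcohol. The C14 ester comes from opening an organocatalytically made cis-β-lactone, and the C9 angelate from esterification after a CBS reduction.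
2. The ten-membered carbocycle is the first ring formed. It is closed at C9–C10 by intramolecular alkyne hydroacylation of an acyclic ynal (the proposed new step), which gives the E-enone directly.
3. The ynal comes from a Z-selective Wittig reaction (C4=C5) between an α-silyloxy ketone (C1–C4, C10, C14, C15) and a C5 phosphonium salt that carries C7.
4. C7, the first stereocentre, is set by an organocatalytic Mukaiyama–Michael addition to an achiral enal; α-methylenation in the same pot builds C11–C13.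
5. All fragments come from achiral commercial materials.

## Route

Step 1
Reactants: 1 4,4-diethoxybut-1-ene; 2 (E)-but-2-enal
Product: 3 (E)-5,5-diethoxypent-2-enal
Conditions: second-generation Hoveyda–Grubbs catalyst (2 mol%), 2 (5 equiv), CH2Cl2, 40 °C
Reagents that add atoms: none
Why: Olefin cross-metathesis of the terminal alkene with excess crotonaldehyde gives the E-enal, driven by loss of propene; no stereocentre is formed.

Step 2
Reactants: 4 S-tert-butyl ethanethioate
Product: 6 1-(tert-butylsulfanyl)-1-(trimethylsilyloxy)ethene, via lithium thioester enolate 5 (not isolated)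
Conditions: LiN(iPr)2, THF, −78 °C; then Me3SiCl, −78 °C to rt
Reagents that add atoms: chlorotrimethylsilane, C[Si](C)(C)Cl
Why: Kinetic enolisation of the thioester and O-silylation give the silyl ketene thioacetal needed for the Mukaiyama–Michael step.

Step 3
Reactants: 3 (E)-5,5-diethoxypent-2-enal; 6 1-(tert-butylsulfanyl)-1-(trimethylsilyloxy)ethene
Product: 8 S-tert-butyl (3S)-5,5-diethoxy-3-(3-oxoprop-1-en-2-yl)pentanethioate, via Michael aldehyde 7 (not isolated)
Conditions: (2S,5S)-5-benzyl-2-tert-butyl-3-methylimidazolidin-4-one·CF3CO2H (20 mol%), CH2Cl2/H2O, −78 °C; then iPrOH, 37% aq. CH2O, pyrrolidine (10 mol%), EtCO2H (10 mol%), 45 °C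
Reagents that add atoms: formaldehyde, C=O
Why: Organocatalytic Mukaiyama–Michael addition in which the benzyl group of the imidazolidinone shields one face of the E-iminium ion so the ketene thioacetal adds to the Re face of the β-carbon and sets C7 (the first stereocentre, 7S in the target), after which the freed aldehyde is α-methylenated by amine-catalysed Mannich condensation–elimination.

Step 4
Reactants: 8 S-tert-butyl (3S)-5,5-diethoxy-3-(3-oxoprop-1-en-2-yl)pentanethioate
Product: 9 (3R)-5,5-diethoxy-3-(3-hydroxyprop-1-en-2-yl)pentan-1-ol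
Conditions: iBu2AlH (6 equiv), CH2Cl2, −78 to 0 °C
Reagents that add atoms: none
Why: Hydride reduction takes the enal (1,2) and the thioester to the two primary alcohols and leaves the acetal and C7 untouched.

Step 5
Reactants: 9 (3R)-5,5-diethoxy-3-(3-hydroxyprop-1-en-2-yl)pentan-1-ol
Product: 10 (3S)-1,1-diethoxy-5-iodo-3-(3-iodoprop-1-en-2-yl)pentane
Conditions: I2, PPh3, imidazole, CH2Cl2, 0 °C to rt
Reagents that add atoms: iodine, II
Why: Appel-type iodination converts both primary alcohols into iodides under buffered conditions that spare the acetal.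

Step 6
Reactants: 10 (3S)-1,1-diethoxy-5-iodo-3-(3-iodoprop-1-en-2-yl)pentane
Product: 11 2-[(3S)-5,5-diethoxy-1-iodopentan-3-yl]prop-2-en-1-yl acetate
Conditions: KOAc (1.05 equiv), DMF, 0 °C
Reagents that add atoms: potassium acetate, CC(=O)[O-].[K+]
Why: SN2 displacement by acetate is much faster at the allylic iodide than at the unactivated primary iodide, and attack at either allylic terminus gives the same 2-substituted allyl acetate.

Step 7
Reactants: 11 2-[(3S)-5,5-diethoxy-1-iodopentan-3-yl]prop-2-en-1-yl acetate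
Product: 12 {(3S)-3-[3-(acetyloxy)prop-1-en-2-yl]-5,5-diethoxypentyl}triphenylphosphonium iodide
Conditions: PPh3, MeCN, 75 °C
Reagents that add atoms: triphenylphosphine, c1ccc(cc1)P(c1ccccc1)c1ccccc1
Why: SN2 quaternisation of the remaining primary iodide gives the Wittig salt; the allylic acetate is inert to PPh3 without a transition metal.

Step 8
Reactants: 13 2-[(tert-butyldimethylsilyl)oxy]acetaldehyde
Product: 14 (±)-1-[(tert-butyldimethylsilyl)oxy]but-3-en-2-ol
Conditions: CH2=CHMgBr, THF, −78 °C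
Reagents that add atoms: vinylmagnesium bromide, C=C[Mg]Br
Why: Grignard 1,2-addition to the aldehyde; the racemic carbinol centre is removed in the next step.

Step 9
Reactants: 14 (±)-1-[(tert-butyldimethylsilyl)oxy]but-3-en-2-ol
Product: 15 1-[(tert-butyldimethylsilyl)oxy]but-3-en-2-one
Conditions: Dess–Martin periodinane, CH2Cl2, 0 °C
Reagents that add atoms: none
Why: Dess–Martin oxidation of the allylic alcohol gives the vinyl ketone under neutral conditions.

Step 10
Reactants: 15 1-[(tert-butyldimethylsilyl)oxy]but-3-en-2-one; 16 1-methoxy-4-[(prop-2-yn-1-yloxy)methyl]benzene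
Product: 17 1-[(tert-butyldimethylsilyl)oxy]-7-[(4-methoxybenzyl)oxy]hept-5-yn-2-one
Conditions: Pd(OAc)2 (5 mol%), PMe3 (20 mol%), acetone, 60 °C
Reagents that add atoms: none
Why: Pd-catalysed conjugate addition of the terminal alkyne C–H bond to the vinyl ketone forms the C1–C2 bond under neutral conditions that tolerate the silyl and PMB ethers.

Step 11
Reactants: 12 {(3S)-3-[3-(acetyloxy)prop-1-en-2-yl]-5,5-diethoxypentyl}triphenylphosphonium iodide; 17 1-[(tert-butyldimethylsilyl)oxy]-7-[(4-methoxybenzyl)oxy]hept-5-yn-2-one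
Product: 19 2-[(3R,5Z)-6-{[(tert-butyldimethylsilyl)oxy]methyl}-1,1-diethoxy-11-[(4-methoxybenzyl)oxy]undec-5-en-9-yn-3-yl]prop-2-en-1-yl acetate, via phosphorus ylide 18 (not isolated)
Conditions: KN(SiMe3)2, THF, −78 °C; then 17, −78 °C to rt
Reagents that add atoms: none
Why: Wittig olefination of an α-silyloxy ketone with a salt-free non-stabilised ylide is Z-selective and places the CH2OTBS group (C15) cis to the C6 chain, which is the geometry needed at C4=C5.

Step 12
Reactants: 19 2-[(3R,5Z)-6-{[(tert-butyldimethylsilyl)oxy]methyl}-1,1-diethoxy-11-[(4-methoxybenzyl)oxy]undec-5-en-9-yn-3-yl]prop-2-en-1-yl acetate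
Product: 20 2-[(3R,5Z)-6-{[(tert-butyldimethylsilyl)oxy]methyl}-11-[(4-methoxybenzyl)oxy]-1-oxoundec-5-en-9-yn-3-yl]prop-2-en-1-yl acetate
Conditions: aq. oxalic acid on SiO2, CH2Cl2, rt
Reagents that add atoms: water, O
Why: Mild acetal hydrolysis on wet silica releases the C9 aldehyde without cleaving the primary silyl ether, the PMB ether or the allylic acetate.

Step 13
Reactants: 20 2-[(3R,5Z)-6-{[(tert-butyldimethylsilyl)oxy]methyl}-11-[(4-methoxybenzyl)oxy]-1-oxoundec-5-en-9-yn-3-yl]prop-2-en-1-yl acetate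
Product: 21 (2E,6Z,9R)-9-[3-(acetyloxy)prop-1-en-2-yl]-6-{[(tert-butyldimethylsilyl)oxy]methyl}-2-{[(4-methoxybenzyl)oxy]methyl}cyclodeca-2,6-dien-1-one
Conditions: Ni(cod)2 (20 mol%), 1,3-bis(2,6-diisopropylphenyl)imidazol-2-ylidene (20 mol%), toluene (0.002 M, syringe-pump addition), 80 °C
Reagents that add atoms: none
Why: Proposed new method: zerovalent nickel–NHC-catalysed redox-neutral intramolecular alkyne hydroacylation in the ten-membered endo mode, in which oxidative cyclisation of aldehyde and alkyne at nickel forms the C9–C10 bond in an oxanickelacyclopentene, β-hydride elimination of the C9–H and C–H reductive elimination release the enone with acyl and hydrogen syn (E geometry, C9 trans to C2), and the exo closure is disfavoured because it would put the trans C4=C5 alkene in a nine-membered ring; the closest known reactions are nickel–phosphine intermolecular hydroacylation of internal alkynes with aldehydes, nickel–NHC intramolecular alkene hydroacylation to five- and six-membered ketones, and nickel-catalysed reductive ynal macrocyclisations of larger rings.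

Step 14
Reactants: 21 (2E,6Z,9R)-9-[3-(acetyloxy)prop-1-en-2-yl]-6-{[(tert-butyldimethylsilyl)oxy]methyl}-2-{[(4-methoxybenzyl)oxy]methyl}cyclodeca-2,6-dien-1-one
Product: 22 (1S,2E,6Z,9R)-9-[3-(acetyloxy)prop-1-en-2-yl]-6-{[(tert-butyldimethylsilyl)oxy]methyl}-2-{[(4-methoxybenzyl)oxy]methyl}cyclodeca-2,6-dien-1-ol
Conditions: (R)-2-methyl-CBS-oxazaborolidine (20 mol%), catecholborane, toluene, −78 °C; aqueous work-up
Reagents that add atoms: none
Why: Corey–Bakshi–Shibata reduction in which the ketone binds the (R)-oxazaborolidine with the trisubstituted alkenyl group as the large substituent, so hydride is delivered under catalyst control to give the 9S allylic alcohol, and catecholborane at −78 °C leaves the alkenes and esters alone.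

Step 15
Reactants: 22 (1S,2E,6Z,9R)-9-[3-(acetyloxy)prop-1-en-2-yl]-6-{[(tert-butyldimethylsilyl)oxy]methyl}-2-{[(4-methoxybenzyl)oxy]methyl}cyclodeca-2,6-dien-1-ol; 23 (Z)-2-methylbut-2-enoic acid (angelic acid)
Product: 25 (1S,2E,6Z,9R)-9-[3-(acetyloxy)prop-1-en-2-yl]-6-{[(tert-butyldimethylsilyl)oxy]methyl}-2-{[(4-methoxybenzyl)oxy]methyl}cyclodeca-2,6-dien-1-yl (2Z)-2-methylbut-2-enoate, via angelic mixed anhydride 24 (not isolated)
Conditions: 23, 2,4,6-trichlorobenzoyl chloride, Et3N, toluene, rt; then 22, 60 °C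
Reagents that add atoms: none
Why: Yamaguchi-type esterification through the mixed anhydride acylates the hindered secondary allylic alcohol with retention at C9, and leaving out DMAP avoids isomerisation of the angelate to the tiglate.

Step 16
Reactants: 25 (1S,2E,6Z,9R)-9-[3-(acetyloxy)prop-1-en-2-yl]-6-{[(tert-butyldimethylsilyl)oxy]methyl}-2-{[(4-methoxybenzyl)oxy]methyl}cyclodeca-2,6-dien-1-yl (2Z)-2-methylbut-2-enoate
Product: 26 (1S,2E,6Z,9R)-9-[3-(acetyloxy)prop-1-en-2-yl]-6-{[(tert-butyldimethylsilyl)oxy]methyl}-2-(hydroxymethyl)cyclodeca-2,6-dien-1-yl (2Z)-2-methylbut-2-enoate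
Conditions: DDQ, CH2Cl2/H2O (pH 7, KH2PO4/K2HPO4), 0 °C
Reagents that add atoms: none
Why: Oxidative PMB ether cleavage by DDQ frees the C14 primary allylic alcohol and leaves the silyl ether, esters and alkenes intact.

Step 17
Reactants: 27 propanoyl chloride; 28 acetaldehyde
Product: 30 (3R,4S)-3,4-dimethyloxetan-2-one, via methylketene 29 (not isolated)
Conditions: O-trimethylsilylquinine (10 mol%), LiClO4, iPr2NEt, CH2Cl2/Et2O, −78 °C
Reagents that add atoms: none
Why: Cinchona-alkaloid-catalysed ketene–aldehyde [2+2] cyclocondensation in which the quinine-derived ammonium Z-enolate of methylketene adds to LiClO4-activated acetaldehyde through a closed transition state, giving the cis-β-lactone and setting both side-chain stereocentres; the (3R,4S) sense is assigned to the quinine series by analogy with related alkaloid-catalysed ketene reactions and must be confirmed on the lactone (the quinidine-derived catalyst gives the antipode).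

Step 18
Reactants: 26 (1S,2E,6Z,9R)-9-[3-(acetyloxy)prop-1-en-2-yl]-6-{[(tert-butyldimethylsilyl)oxy]methyl}-2-(hydroxymethyl)cyclodeca-2,6-dien-1-yl (2Z)-2-methylbut-2-enoate; 30 (3R,4S)-3,4-dimethyloxetan-2-one
Product: 31 (1S,2E,6Z,9R)-9-[3-(acetyloxy)prop-1-en-2-yl]-6-{[(tert-butyldimethylsilyl)oxy]methyl}-2-({[(2R,3S)-3-hydroxy-2-methylbutanoyl]oxy}methyl)cyclodeca-2,6-dien-1-yl (2Z)-2-methylbut-2-enoate
Conditions: La(OtBu)3 (10 mol%), 30 (2 equiv), THF, 0 °C
Reagents that add atoms: none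
Why: Lanthanide-alkoxide-catalysed alcoholysis of the strained β-lactone goes by acyl–oxygen cleavage, so the C14 alcohol is acylated and both lactone stereocentres are retained as the (2R,3S)-3-hydroxy-2-methylbutanoate.

Step 19
Reactants: 31 (1S,2E,6Z,9R)-9-[3-(acetyloxy)prop-1-en-2-yl]-6-{[(tert-butyldimethylsilyl)oxy]methyl}-2-({[(2R,3S)-3-hydroxy-2-methylbutanoyl]oxy}methyl)cyclodeca-2,6-dien-1-yl (2Z)-2-methylbut-2-enoate
Product: 32 (1S,2E,6Z,9R)-9-[3-(acetyloxy)prop-1-en-2-yl]-6-(hydroxymethyl)-2-({[(2R,3S)-3-hydroxy-2-methylbutanoyl]oxy}methyl)cyclodeca-2,6-dien-1-yl (2Z)-2-methylbut-2-enoate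
Conditions: HF·pyridine, pyridine, THF, 0 °C to rt
Reagents that add atoms: none
Why: Buffered fluoride desilylation removes the primary allylic TBS ether without ester cleavage or acyl migration.

Step 20
Reactants: 32 (1S,2E,6Z,9R)-9-[3-(acetyloxy)prop-1-en-2-yl]-6-(hydroxymethyl)-2-({[(2R,3S)-3-hydroxy-2-methylbutanoyl]oxy}methyl)cyclodeca-2,6-dien-1-yl (2Z)-2-methylbut-2-enoate
Product: 33 CNP0316239.2, (4S,5R,7S,9S)-12-acetoxy-9-[(Z)-2-methylbut-2-enoyloxy]-4,5-epoxy-15-hydroxy-14-[(2R,3S)-3-hydroxy-2-methylbutanoyloxy]germacra-1(10)E,11(13)-diene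
Conditions: Ti(OiPr)4 (20 mol%), L-(+)-diethyl tartrate (24 mol%), tBuOOH, 4 Å molecular sieves, CH2Cl2, −20 °C
Reagents that add atoms: tert-butyl hydroperoxide, CC(C)(C)OO
Why: Sharpless asymmetric epoxidation, in which only C4=C5 carries a free allylic hydroxyl and the titanium–L-(+)-tartrate catalyst delivers oxygen to the face that gives the 4S,5R epoxide (the same sense as nerol giving the 2S,3R epoxy alcohol).

## Compound list

1 | 4,4-diethoxybut-1-ene | C=CCC(OCC)OCC | starting material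
2 | (E)-but-2-enal | C/C=C/C=O | starting material
3 | (E)-5,5-diethoxypent-2-enal | O=C/C=C/CC(OCC)OCC | intermediate
4 | S-tert-butyl ethanethioate | CC(=O)SC(C)(C)C | starting material
5 | lithium 1-(tert-butylsulfanyl)ethen-1-olate | [Li+].[O-]C(=C)SC(C)(C)C | intermediate
6 | 1-(tert-butylsulfanyl)-1-(trimethylsilyloxy)ethene | C=C(O[Si](C)(C)C)SC(C)(C)C | intermediate
7 | S-tert-butyl (3S)-5,5-diethoxy-3-(2-oxoethyl)pentanethioate | O=CC[C@@H](CC(OCC)OCC)CC(=O)SC(C)(C)C | intermediate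
8 | S-tert-butyl (3S)-5,5-diethoxy-3-(3-oxoprop-1-en-2-yl)pentanethioate | O=CC(=C)[C@@H](CC(OCC)OCC)CC(=O)SC(C)(C)C | intermediate
9 | (3R)-5,5-diethoxy-3-(3-hydroxyprop-1-en-2-yl)pentan-1-ol | OCC(=C)[C@@H](CC(OCC)OCC)CCO | intermediate
10 | (3S)-1,1-diethoxy-5-iodo-3-(3-iodoprop-1-en-2-yl)pentane | ICC(=C)[C@@H](CC(OCC)OCC)CCI | intermediate
11 | 2-[(3S)-5,5-diethoxy-1-iodopentan-3-yl]prop-2-en-1-yl acetate | CC(=O)OCC(=C)[C@@H](CC(OCC)OCC)CCI | intermediate
12 | {(3S)-3-[3-(acetyloxy)prop-1-en-2-yl]-5,5-diethoxypentyl}triphenylphosphonium iodide | CC(=O)OCC(=C)[C@@H](CC(OCC)OCC)CC[P+](c1ccccc1)(c1ccccc1)c1ccccc1.[I-] | intermediate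
13 | 2-[(tert-butyldimethylsilyl)oxy]acetaldehyde | O=CCO[Si](C)(C)C(C)(C)C | starting material
14 | (±)-1-[(tert-butyldimethylsilyl)oxy]but-3-en-2-ol | C=CC(O)CO[Si](C)(C)C(C)(C)C | intermediate
15 | 1-[(tert-butyldimethylsilyl)oxy]but-3-en-2-one | C=CC(=O)CO[Si](C)(C)C(C)(C)C | intermediate
16 | 1-methoxy-4-[(prop-2-yn-1-yloxy)methyl]benzene | C#CCOCc1ccc(OC)cc1 | starting material
17 | 1-[(tert-butyldimethylsilyl)oxy]-7-[(4-methoxybenzyl)oxy]hept-5-yn-2-one | COc1ccc(COCC#CCCC(=O)CO[Si](C)(C)C(C)(C)C)cc1 | intermediate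
18 | {(3S)-3-[3-(acetyloxy)prop-1-en-2-yl]-5,5-diethoxypentylidene}triphenylphosphorane | CC(=O)OCC(=C)[C@@H](CC(OCC)OCC)CC=P(c1ccccc1)(c1ccccc1)c1ccccc1 | intermediate
19 | 2-[(3R,5Z)-6-{[(tert-butyldimethylsilyl)oxy]methyl}-1,1-diethoxy-11-[(4-methoxybenzyl)oxy]undec-5-en-9-yn-3-yl]prop-2-en-1-yl acetate | CC(=O)OCC(=C)[C@@H](CC(OCC)OCC)C/C=C(\CO[Si](C)(C)C(C)(C)C)CCC#CCOCc1ccc(OC)cc1 | intermediate
20 | 2-[(3R,5Z)-6-{[(tert-butyldimethylsilyl)oxy]methyl}-11-[(4-methoxybenzyl)oxy]-1-oxoundec-5-en-9-yn-3-yl]prop-2-en-1-yl acetate | CC(=O)OCC(=C)[C@@H](CC=O)C/C=C(\CO[Si](C)(C)C(C)(C)C)CCC#CCOCc1ccc(OC)cc1 | intermediate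
21 | (2E,6Z,9R)-9-[3-(acetyloxy)prop-1-en-2-yl]-6-{[(tert-butyldimethylsilyl)oxy]methyl}-2-{[(4-methoxybenzyl)oxy]methyl}cyclodeca-2,6-dien-1-one | C=C(COC(C)=O)[C@H]1CC(=O)/C(COCc2ccc(OC)cc2)=C/CC/C(CO[Si](C)(C)C(C)(C)C)=C/C1 | intermediate
22 | (1S,2E,6Z,9R)-9-[3-(acetyloxy)prop-1-en-2-yl]-6-{[(tert-butyldimethylsilyl)oxy]methyl}-2-{[(4-methoxybenzyl)oxy]methyl}cyclodeca-2,6-dien-1-ol | C=C(COC(C)=O)[C@H]1C[C@H](O)/C(COCc2ccc(OC)cc2)=C/CC/C(CO[Si](C)(C)C(C)(C)C)=C/C1 | intermediate
23 | (Z)-2-methylbut-2-enoic acid (angelic acid) | C/C=C(/C)C(=O)O | starting material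
24 | (Z)-2-methylbut-2-enoic 2,4,6-trichlorobenzoic anhydride | C/C=C(/C)C(=O)OC(=O)c1c(Cl)cc(Cl)cc1Cl | intermediate
25 | (1S,2E,6Z,9R)-9-[3-(acetyloxy)prop-1-en-2-yl]-6-{[(tert-butyldimethylsilyl)oxy]methyl}-2-{[(4-methoxybenzyl)oxy]methyl}cyclodeca-2,6-dien-1-yl (2Z)-2-methylbut-2-enoate | C=C(COC(C)=O)[C@H]1C[C@H](OC(=O)/C(C)=C\C)/C(COCc2ccc(OC)cc2)=C/CC/C(CO[Si](C)(C)C(C)(C)C)=C/C1 | intermediate
26 | (1S,2E,6Z,9R)-9-[3-(acetyloxy)prop-1-en-2-yl]-6-{[(tert-butyldimethylsilyl)oxy]methyl}-2-(hydroxymethyl)cyclodeca-2,6-dien-1-yl (2Z)-2-methylbut-2-enoate | C=C(COC(C)=O)[C@H]1C[C@H](OC(=O)/C(C)=C\C)/C(CO)=C/CC/C(CO[Si](C)(C)C(C)(C)C)=C/C1 | intermediate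
27 | propanoyl chloride | CCC(=O)Cl | starting material
28 | acetaldehyde | CC=O | starting material
29 | methylketene (prop-1-en-1-one) | CC=C=O | intermediate
30 | (3R,4S)-3,4-dimethyloxetan-2-one | C[C@H]1C(=O)O[C@H]1C | intermediate
31 | (1S,2E,6Z,9R)-9-[3-(acetyloxy)prop-1-en-2-yl]-6-{[(tert-butyldimethylsilyl)oxy]methyl}-2-({[(2R,3S)-3-hydroxy-2-methylbutanoyl]oxy}methyl)cyclodeca-2,6-dien-1-yl (2Z)-2-methylbut-2-enoate | C=C(COC(C)=O)[C@H]1C[C@H](OC(=O)/C(C)=C\C)/C(COC(=O)[C@H](C)[C@H](C)O)=C/CC/C(CO[Si](C)(C)C(C)(C)C)=C/C1 | intermediate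
32 | (1S,2E,6Z,9R)-9-[3-(acetyloxy)prop-1-en-2-yl]-6-(hydroxymethyl)-2-({[(2R,3S)-3-hydroxy-2-methylbutanoyl]oxy}methyl)cyclodeca-2,6-dien-1-yl (2Z)-2-methylbut-2-enoate | C=C(COC(C)=O)[C@H]1C[C@H](OC(=O)/C(C)=C\C)/C(COC(=O)[C@H](C)[C@H](C)O)=C/CC/C(CO)=C/C1 | intermediate
33 | CNP0316239.2, (4S,5R,7S,9S)-12-acetoxy-9-angeloyloxy-4,5-epoxy-15-hydroxy-14-[(2R,3S)-3-hydroxy-2-methylbutanoyloxy]germacra-1(10)E,11(13)-diene | C=C(COC(C)=O)[C@H]1C[C@H](OC(=O)/C(C)=C\C)/C(COC(=O)[C@H](C)[C@H](C)O)=C/CC[C@@]2(CO)O[C@@H]2C1 | target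

## Step count and risks

Total step count: 20. Longest linear sequence: 15 (steps 1, 3–7, 11–16, 18–20).

**Step 13 (proposed new macrocyclisation).** It may fail through aldehyde dimerisation or decarbonylation, through insertion of zerovalent nickel into the allylic acetate, or simply because the medium ring does not close. The fallback uses known chemistry, a Nozaki–Hiyama–Kishi ring closure. It sets out from 19. Syn hydrostannation (Bu3SnH, Pd(PPh3)2Cl2 cat., THF) puts tin on the alkyne carbon next to the CH2OPMB group and gives the E-vinylstannane F1. Iododestannylation (I2, CH2Cl2, 0 °C) gives the vinyl iodide F2 with retention. Acetal hydrolysis (aq. oxalic acid on SiO2) gives the iodo aldehyde F3. CrCl2 (excess) with NiCl2 (cat.) in DMSO/THF at high dilution closes the ring to the macrocyclic allylic alcohol F4 as a C9 epimer mixture. Dess–Martin oxidation of F4 comes back to the route at 21.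

**Step 14 (CBS reduction on the macrocycle).** The ring's own facial bias may override the catalyst. The fallback sets out from 21 and uses the enantiomeric (S)-2-methyl-CBS-oxazaborolidine with catecholborane, which is then the matched pair and gives the (9R)-alcohol F5. Mitsunobu esterification of F5 with 23 (PPh3, diisopropyl azodicarboxylate, toluene, 0 °C) inverts C9 and installs the angelate in one operation. It comes back to the route at 25.

**Step 20 (late Sharpless epoxidation).** The titanium–tartrate catalyst may be mismatched with the accessible ring conformer, or may open the acid-sensitive epoxy alcohol. The fallback sets out from 31, before desilylation, and uses a non-directed organocatalytic dioxirane epoxidation: the D-fructose-derived Shi ketone with KHSO5 (as its triple salt 2KHSO5·KHSO4·K2SO4), K2CO3, MeCN/dimethoxymethane/H2O, 0 °C. C4=C5 is the most electron-rich alkene, and the spiro transition-state model predicts the 4S,5R epoxy silyl ether F6. Desilylation of F6 with HF·pyridine comes back to the route at 33.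

## Further compounds

F1 | step 13 | 2-[(3R,5Z,9E)-6-{[(tert-butyldimethylsilyl)oxy]methyl}-1,1-diethoxy-11-[(4-methoxybenzyl)oxy]-10-(tributylstannyl)undeca-5,9-dien-3-yl]prop-2-en-1-yl acetate | CC(=O)OCC(=C)[C@@H](CC(OCC)OCC)C/C=C(\CO[Si](C)(C)C(C)(C)C)CC/C=C(\COCc1ccc(OC)cc1)[Sn](CCCC)(CCCC)CCCC
F2 | step 13 | 2-[(3R,5Z,9E)-6-{[(tert-butyldimethylsilyl)oxy]methyl}-1,1-diethoxy-10-iodo-11-[(4-methoxybenzyl)oxy]undeca-5,9-dien-3-yl]prop-2-en-1-yl acetate | CC(=O)OCC(=C)[C@@H](CC(OCC)OCC)C/C=C(\CO[Si](C)(C)C(C)(C)C)CC/C=C(\COCc1ccc(OC)cc1)I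
F3 | step 13 | 2-[(3R,5Z,9E)-6-{[(tert-butyldimethylsilyl)oxy]methyl}-10-iodo-11-[(4-methoxybenzyl)oxy]-1-oxoundeca-5,9-dien-3-yl]prop-2-en-1-yl acetate | CC(=O)OCC(=C)[C@@H](CC=O)C/C=C(\CO[Si](C)(C)C(C)(C)C)CC/C=C(\COCc1ccc(OC)cc1)I
F4 | step 13 | (2E,6Z,9R)-9-[3-(acetyloxy)prop-1-en-2-yl]-6-{[(tert-butyldimethylsilyl)oxy]methyl}-2-{[(4-methoxybenzyl)oxy]methyl}cyclodeca-2,6-dien-1-ol (mixture of C1 epimers) | C=C(COC(C)=O)[C@H]1CC(O)/C(COCc2ccc(OC)cc2)=C/CC/C(CO[Si](C)(C)C(C)(C)C)=C/C1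
F5 | step 14 | (1R,2E,6Z,9R)-9-[3-(acetyloxy)prop-1-en-2-yl]-6-{[(tert-butyldimethylsilyl)oxy]methyl}-2-{[(4-methoxybenzyl)oxy]methyl}cyclodeca-2,6-dien-1-ol | C=C(COC(C)=O)[C@H]1C[C@@H](O)/C(COCc2ccc(OC)cc2)=C/CC/C(CO[Si](C)(C)C(C)(C)C)=C/C1
F6 | step 20 | 15-O-(tert-butyldimethylsilyl) ether of 33, (4S,5R,7S,9S)-configured | C=C(COC(C)=O)[C@H]1C[C@H](OC(=O)/C(C)=C\C)/C(COC(=O)[C@H](C)[C@H](C)O)=C/CC[C@@]2(CO[Si](C)(C)C(C)(C)C)O[C@@H]2C1
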